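## The problem

Target 26 is a single cyclohexene, numbered here C1 (alkynyl carbon), C2 (=CH), C3 (OAc), C4 (OMe), C5 (OH), C6 (OH); the same numbers are used for every ring intermediate. C3–C6 are four contiguous oxygenated stereocentres, (3S,4R,5S,6S), in a cis–trans–cis array, and the oxygens carry three different decorations, so O3, O4 and the O5/O6 pair must be told apart, as must C1 from C2. The C1 substituent is a ten-carbon chain joined by a C(sp2)–C(sp) bond: a 2-substituted 1-en-3-yne, a skipped (E)-alkene and a tertiary allylic alcohol. C4 and C5 form a trans-diol that can be bought, and each can direct its outer neighbour (C4→C3, C5→C6) by 1,2-induction, but no remote centre exists to correct an error. The fragile points are the acetate (it migrates to a free cis-vicinal hydroxyl under base), every ketone intermediate with a β-oxygen (E1cB loss, then aromatization), the enyne (metathesis catalysts, hydrometalation, polymerization) and the tertiary allylic alcohol (ionization in acid), so the chain has to arrive late and under near-neutral conditions. The enabling feature is a hidden symmetry: without methyl, acetyl and alkynyl groups, the C3–C6 tetrol on the C1=C2 alkene is conduritol E, which has a C2 axis through the midpoints of C1=C2 and C4–C5, and its C4,C5 trans-diol has the configuration of L-tartaric acid. C1 and C2 are then the inner carbons of two identical vinyl carbinol arms, so the ring can be built in two directions from a tartrate and closed across C1=C2 by olefin metathesis.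

## Retrosynthesis

**C1–C(sp) bond (26 ⇒ 25 ⇒ 17 + 24).** The last cut separates ring and chain: Sonogashira coupling of vinyl iodide 17 with terminal enyne 24, followed only by removal of one silyl group from 25. Compared with growing the chain on the ring, this keeps the acid-labile carbinol and the enyne away from all ring chemistry and makes the route convergent. 17 holds all four stereocentres; 24 is achiral. The forward coupling must tolerate a free allylic hydroxyl, an acetate and a silyl ether.

**C1–I bond and the C6 oxidation level (17 ⇒ 16 ⇒ 15 ⇒ 14 ⇒ 13).** No dependable method replaces the vinylic hydrogen of an allylic alcohol by iodine, so C1 is activated through a C6 ketone: allylic oxidation of 13 to 14, silylation of O5 (15), α-iodination (16) and reduction (17). The price is that C6 is erased and must be re-set cis to O5. A small hydride attacking the enone half-chair axially would tend to give the trans-diol. O5 therefore receives a bulky silyl group and the reduction is put under catalyst control, at the cost of two extra steps.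

**O3–acetyl bond (13 ⇒ 10).** Triol 10 has one cis-vicinal diol (C5/C6) and one isolated hydroxyl (C3). A transient cyclic boronate on the diol leaves O3 as the only acylable oxygen. Placing the acetate after the methyl ether means it never has a free cis neighbour to migrate to.

**O4–CH3 bond (10 ⇒ 9 ⇒ 8).** The methyl ether is traced to monomethylation of diol 8, whose two free hydroxyls are exchanged by the C2 axis. Whichever oxygen reacts becomes O4; its cis neighbour is then C3, the other carbinol is C6, and C1 is the alkene carbon next to C6. One alkylation settles three regiochemical questions; the reagent is asked only to stop at one methyl group.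

**Protecting-group exchange (8 ⇒ 7 ⇒ 6).** The outer hydroxyls of 6 are silylated (7) and the inner acetonide is removed (8). The outer groups must survive mild acid and must not migrate; both steps keep the C2 axis.

**C1=C2 bond (6 ⇒ 5), the key cut.** Cutting the alkene, rather than a ring σ-bond (aldol, carbonyl addition), creates no stereocentre and passes through the C2 axis, so both halves of precursor 5 are identical. 5 is acyclic and needs only two equivalent terminal alkenes. The forward step is ring-closing metathesis with an N-heterocyclic-carbene ruthenium alkylidene, which must close a ring trans-fused to the dioxolane in the presence of free allylic hydroxyls.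

**Two vinyl–carbinol bonds (5 ⇒ 4 + 3 ⇒ 1 + 2).** Both C–C bonds between the carbinols and the vinyl groups are cut at once. The dialdehyde 4 comes from tartrate acetonide 1 and is never isolated; the nucleophile 3 comes from 2. The forward step must add twice with Felkin–Anh (anti) selectivity to give the 3,4-anti/5,6-anti diol.

**Side chain (24 ⇒ 23 ⇒ 21 + 22; 21 ⇒ 19 + 20; 19 ⇒ 18).** The enyne is cut at its C(sp2)–C(sp) bond (bromodiene 21 plus silylacetylene 22) and the skipped diene at the allyl–vinyl bond (stannane 19 plus dibromide 20). 19 is the hydrostannation product of alkynol 18. Each forward step must preserve the (E)-alkene and the unconjugated 1,4-diene.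

## Roads not taken

**Alternative 1:** chiral pool from shikimic acid A1. The cut is at the C5–O and C6–O bonds, with the ring and the cis C3/C4 oxygens bought. A1 is converted into benzyl ester A2 (shikimate O3 methylated, O4 and O5 acetylated), and OsO4 with N-methylmorpholine N-oxide dihydroxylates the ring alkene anti to the allylic methoxy group to give diol A3. In target numbering this sets C5–OH correctly. The ester-bearing carbon becomes C6 once its carboxyl carbon is excised, and β-elimination of the remaining acetate gives an enone of the same type as 14, so iodination, coupling and C6 reduction would follow as in the chosen plan.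
- Merits: the ring and two stereocentres (C3, C4) are present from the start with no epimer risk, which is more secure than a double carbonyl addition, and the anti-dihydroxylation rule is dependable.
- Weak points: the alkene of A2 is trisubstituted and ester-deactivated, hence slow to osmylate. O3 of A1 must be methylated selectively, although the easily formed cyclic derivatives of A1 bridge O3/O4 and expose O5. One carbon, one oxygenated stereocentre of A1 and the tertiary carbinol of A3 are made or bought only to be destroyed.
- Comparison: better in stereochemical security at C3/C4 and needs no metathesis, but it is no shorter and ends in the same C6 problem. The chosen plan sets against it a starting material whose every carbon and oxygen is used, and a symmetry that reduces protecting-group work to one monomethylation.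

**Alternative 2:** an acyclic chain from L-arabinose A4, closed at C1–C6. A4 supplies C3, C4 and C5, its aldehyde carbon becomes C6, and its C5 is extended to the (Z)-bromoenyne of aldehyde A5. CrCl2 with catalytic NiCl2 converts the alkenyl bromide into an alkenylchromium species that adds to the aldehyde (Nozaki–Hiyama–Kishi cyclization), forming the ring, the C1–C6 bond and the C6 carbinol of A6.
- Merits: the alkyne is on C1 before the ring exists, so neither the C6 oxidation–reduction nor the iodination is needed. In this respect the road is better than the chosen one.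
- Weak points: C6 is created in the cyclization with no guarantee of the cis relationship to O5. A5 requires a long linear sequence from A4 (three adjacent hydroxyls differentiated, aldehyde masked, bromoalkene geometry controlled). The chromium reagent is used in stoichiometric excess. A6 carries the same silyl group on O3 and O5, which must later be told apart to place the acetate, and it still needs alkyne unmasking and a second coupling with a vinyl bromide such as 21.
- Comparison: fewer redox steps on the ring but many more before it. The chosen plan sets against it a cyclization substrate made in one operation from 1, a catalytic ring closure that creates no stereocentre, and a symmetry-based answer to the O3/O5 problem that A6 leaves open.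

**Alternative 3:** D-galactose A7 rewired by Ferrier carbocyclization. The cut is the ring C2–C3 bond. A7 is taken to enopyranoside A8 (O2 methylated, O3/O4 bridged as acetonide). Hg(OCOCF3)2-catalysed hydration of its enol ether opens the pyranose to a keto-aldehyde, and an intramolecular aldol closes the carbocycle to β-hydroxy ketone A9 (ketone at C1, CH2 at C2).
- Merits: C4, C5 and C6 come from the sugar in their final oxidation state, and the ketone sits at C1. An enol triflate towards C2 and a Sonogashira coupling could then install the C1=C2 alkene and the chain without touching C6. On paper this is the shortest answer to the C1/C6 problem and better than the chosen plan there.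
- Weak points: C3 is created in the aldol, and nothing in A9 enforces the cis relationship to O4. O3 is β to the ketone, and the enolate towards C2 that triflation needs is the one that expels it (E1cB), which is the usual fate of such aldols. Mercury is required, and A8 takes several protecting-group steps from A7.
- Comparison: better in redox economy at C6, weaker at C3. The chosen plan sets against it a C3 centre made by 1,2-induced addition to an aldehyde and an acetate that is never β to a carbanion.

Key step: step 2

Remark: 1 is bought as the catalogue acetonide of dimethyl L-tartrate; ring locants in the names below follow the target numbering of this proposal (C1 alkynyl carbon to C6), not lowest-locant rules; TBS = tert-butyldimethylsilyl.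

## Route

Step 1
Reactants: 1 dimethyl (4R,5R)-2,2-dimethyl-1,3-dioxolane-4,5-dicarboxylate (dimethyl 2,3-O-isopropylidene-L-tartrate); 2 vinylmagnesium bromide
Product: 5 (3S,4S,5S,6S)-4,5-O-isopropylideneocta-1,7-diene-3,4,5,6-tetrol, via divinylzinc 3 (not isolated), via acetonide dialdehyde 4 (not isolated)
Conditions: i-Bu2AlH (2.1 equiv), toluene, −78 °C; then 3 [from 2 (4.4 equiv) and ZnCl2 (2.2 equiv), THF, 0 °C], −78 °C → rt; aq. KNaC4H4O6; chromatography
Reagents that add atoms: none
Why: Low-temperature i-Bu2AlH reduction stops at the bis(aluminium hemiacetal), so dialdehyde 4 is released only as it is consumed and cannot epimerize; each 1,2-addition of the vinylzinc follows the Felkin–Anh model (nucleophile anti to the dioxolane C–O bond, a poor chelator), which should make both new carbinols anti to their neighbours (3S and 6S) and keep the C2 axis.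

Step 2
Reactants: 5 (3S,4S,5S,6S)-4,5-O-isopropylideneocta-1,7-diene-3,4,5,6-tetrol
Product: 6 (3S,4S,5S,6S)-4,5-O-isopropylidenecyclohex-1-ene-3,4,5,6-tetrol (4,5-O-isopropylidene-conduritol E)
Conditions: second-generation Grubbs catalyst RuCl2(=CHPh)(H2IMes)(PCy3) (5 mol %), degassed CH2Cl2 (0.005 M), 40 °C
Reagents that add atoms: none
Why: Ring-closing olefin metathesis: the ruthenium benzylidene exchanges with one terminal vinyl group (the two are homotopic, so the choice is immaterial), the new alkylidene adds to the second vinyl group in an intramolecular [2+2] cycloaddition, and cycloreversion of the ruthenacyclobutane expels ethylene and forms C1=C2. The closest known reaction type is the metathesis of polyoxygenated octa-1,7-dienes to conduritol derivatives. The ring closes as a six-membered carbocycle between the two inner sp2 carbons across the four-carbon C3–C6 tether, trans-fused to the dioxolane; this fusion adds strain, which is why the N-heterocyclic-carbene catalyst is specified and not the bis(phosphine) one. No stereocentre is formed, the four existing ones are spectators, and 6 keeps the C2 axis on which the later monomethylation depends. The selectivity needed is cyclization over intermolecular diene metathesis; high dilution, irreversible loss of ethylene at reflux and the kinetic ease of six-ring formation should secure it. Both alkenes are monosubstituted and no alkyne is present to divert the carbene. The free allylic hydroxyls are tolerated by this catalyst, so no protecting-group step precedes the ring closure; degassing and a short reaction time limit ruthenium hydride isomerization of the allylic alcohols.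

Step 3
Reactants: 6 (3S,4S,5S,6S)-4,5-O-isopropylidenecyclohex-1-ene-3,4,5,6-tetrol
Product: 7 (3S,4R,5R,6S)-3,6-bis(tert-butyldimethylsilyloxy)-4,5-(isopropylidenedioxy)cyclohex-1-ene
Conditions: TBSOTf (2.4 equiv), 2,6-lutidine, CH2Cl2, 0 °C
Reagents that add atoms: tert-butyldimethylsilyl trifluoromethanesulfonate, CC(C)(C)[Si](C)(C)OS(=O)(=O)C(F)(F)F
Why: Silyl ether formation at the two equivalent allylic hydroxyls; the silyl ethers mask O3 and O6 during acetonide removal and methylation and are removed together by fluoride.

Step 4
Reactants: 7 (3S,4R,5R,6S)-3,6-bis(tert-butyldimethylsilyloxy)-4,5-(isopropylidenedioxy)cyclohex-1-ene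
Product: 8 (3S,4R,5R,6S)-3,6-bis(tert-butyldimethylsilyloxy)cyclohex-1-ene-4,5-diol
Conditions: PPTS (cat.), MeOH, 40 °C
Reagents that add atoms: none
Why: Acid-catalysed transacetalization to methanol should remove the strained trans-fused dioxolane much faster than it cleaves secondary silyl ethers, revealing the C2-symmetric trans-diol.

Step 5
Reactants: 8 (3S,4R,5R,6S)-3,6-bis(tert-butyldimethylsilyloxy)cyclohex-1-ene-4,5-diol
Product: 9 (3S,4R,5R,6S)-3,6-bis(tert-butyldimethylsilyloxy)-4-methoxycyclohex-1-en-5-ol
Conditions: Ag2O (1.5 equiv), MeI, 4 Å molecular sieves, MeCN, 40 °C, dark; stopped before complete conversion, recovered 8 recycled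
Reagents that add atoms: iodomethane, CI
Why: Purdie methylation under near-neutral conditions, which avoids base-induced silyl migration between cis-vicinal oxygens; because the C2 axis exchanges the two hydroxyls of 8, monomethylation gives one compound whichever oxygen reacts, and Ag2O is known to favour monoalkylation of symmetric diols.

Step 6
Reactants: 9 (3S,4R,5R,6S)-3,6-bis(tert-butyldimethylsilyloxy)-4-methoxycyclohex-1-en-5-ol
Product: 10 (3S,4S,5S,6S)-4-methoxycyclohex-1-ene-3,5,6-triol
Conditions: Bu4NF (2.5 equiv), THF, 0 °C → rt; non-aqueous work-up (CaCO3, sulfonic acid resin, MeOH)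
Reagents that add atoms: none
Why: Fluoride cleavage of both silyl ethers (Si–F bond formation) gives the triol whose only cis-vicinal diol is C5/C6.

Step 7
Reactants: 10 (3S,4S,5S,6S)-4-methoxycyclohex-1-ene-3,5,6-triol
Product: 13 (3S,4R,5S,6S)-3-acetoxy-4-methoxycyclohex-1-ene-5,6-diol, via cyclic phenylboronate 11 (not isolated), via boronate acetate 12 (not isolated)
Conditions: PhB(OH)2 (1.05 equiv), toluene, reflux, Dean–Stark; then Ac2O, pyridine, DMAP (cat.), 0 °C → rt; then pinacol, rt
Reagents that add atoms: acetic anhydride, CC(=O)OC(C)=O
Why: Transient boronate protection: only the cis-C5/C6 diol can form a five-membered dioxaborolane (O3 is trans-1,3 to O5 and its cis neighbour is the methyl ether), so DMAP-catalysed acylation is confined to O3 and transesterification with pinacol then frees the diol; the acetate has no free cis-vicinal hydroxyl to migrate to.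

Step 8
Reactants: 13 (3S,4R,5S,6S)-3-acetoxy-4-methoxycyclohex-1-ene-5,6-diol
Product: 14 (3S,4R,5R)-3-acetoxy-5-hydroxy-4-methoxycyclohex-1-en-6-one
Conditions: activated MnO2 (excess), CH2Cl2, rt
Reagents that add atoms: none
Why: Chemoselective MnO2 oxidation of the allylic secondary alcohol at C6; the saturated C5 carbinol and the allylic acetate are not oxidized under these neutral heterogeneous conditions.

Step 9
Reactants: 14 (3S,4R,5R)-3-acetoxy-5-hydroxy-4-methoxycyclohex-1-en-6-one
Product: 15 (3S,4S,5R)-3-acetoxy-5-(tert-butyldimethylsilyloxy)-4-methoxycyclohex-1-en-6-one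
Conditions: TBSOTf (1.2 equiv), 2,6-lutidine, CH2Cl2, −78 → −40 °C
Reagents that add atoms: tert-butyldimethylsilyl trifluoromethanesulfonate, CC(C)(C)[Si](C)(C)OS(=O)(=O)C(F)(F)F
Why: Silylation of the α-hydroxy ketone blocks enediol tautomerization, removes the acidic proton before the borane reduction and places a large group on the O5 face next to the carbonyl; at low temperature with a hindered pyridine base, O-silylation outruns enol silylation.

Step 10
Reactants: 15 (3S,4S,5R)-3-acetoxy-5-(tert-butyldimethylsilyloxy)-4-methoxycyclohex-1-en-6-one
Product: 16 (3S,4S,5R)-3-acetoxy-5-(tert-butyldimethylsilyloxy)-1-iodo-4-methoxycyclohex-1-en-6-one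
Conditions: I2 (2 equiv), pyridine/CH2Cl2 (1:1), 0 °C → rt; aq. Na2S2O3
Reagents that add atoms: iodine, II
Why: α-Iodination of a cyclic enone by conjugate addition of pyridine, iodination of the enolate and elimination (Baylis–Hillman-type sequence); pyridine is too weak a base to trigger β-elimination of the C4 methoxy group, and only C1 can be iodinated.

Step 11
Reactants: 16 (3S,4S,5R)-3-acetoxy-5-(tert-butyldimethylsilyloxy)-1-iodo-4-methoxycyclohex-1-en-6-one
Product: 17 (3S,4S,5S,6R)-3-acetoxy-5-(tert-butyldimethylsilyloxy)-1-iodo-4-methoxycyclohex-1-en-6-ol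
Conditions: (S)-Me-CBS oxazaborolidine (C18H20BNO, 0.5 equiv), catecholborane (2 equiv), toluene, −78 → −40 °C
Reagents that add atoms: none
Why: Corey–Bakshi–Shibata reduction: the oxazaborolidine should bind the carbonyl lone pair anti to the in-plane iodine (iodoalkenyl carbon as the large group), and the (S)-catalyst then delivers hydride to the ring face opposite the C5 silyloxy group, so catalyst control and the steric bias of the substrate reinforce each other and the new C6 hydroxyl is cis to O5 (6R here only because iodine changes the CIP priorities); acetate and vinyl iodide are inert to catecholborane at low temperature.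

Step 12
Reactants: 18 2-methylbut-3-yn-2-ol
Product: 19 (E)-2-methyl-4-(tributylstannyl)but-3-en-2-ol
Conditions: Bu3SnH (1.1 equiv), AIBN (cat.), neat, 85 °C
Reagents that add atoms: tributyltin hydride, CCCC[SnH](CCCC)CCCC
Why: Radical hydrostannation of a terminal alkyne; the stannyl radical adds at the terminus and reversible addition–elimination equilibrates the product to the (E)-alkenylstannane.

Step 13
Reactants: 19 (E)-2-methyl-4-(tributylstannyl)but-3-en-2-ol; 20 2,3-dibromopropene
Product: 21 (E)-6-bromo-2-methylhepta-3,6-dien-2-ol
Conditions: Pd2(dba)3 (2.5 mol %), P(2-furyl)3 (10 mol %), 20 (1.5 equiv), THF, 50 °C; aq. KF work-up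
Reagents that add atoms: none
Why: Stille allyl–vinyl coupling: zerovalent palladium ionizes the allylic C–Br bond of 20 far faster than it inserts into the vinylic one, the two allyl termini are equivalent, and transmetalation–reductive elimination keep the (E)-geometry, giving the skipped diene with the 2-bromoalkene intact.

Step 14
Reactants: 21 (E)-6-bromo-2-methylhepta-3,6-dien-2-ol; 22 ethynyltrimethylsilane
Product: 23 (E)-2-methyl-6-methylidene-8-(trimethylsilyl)oct-3-en-7-yn-2-ol
Conditions: PdCl2(PPh3)2 (3 mol %), CuI (6 mol %), i-Pr2NH, THF, 45 °C
Reagents that add atoms: none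
Why: Sonogashira coupling of a 2-bromo-1-alkene with a silyl-protected acetylene builds the 2-substituted 1-en-3-yne; the amine is too weak a base to move the 1,4-diene into conjugation.

Step 15
Reactants: 23 (E)-2-methyl-6-methylidene-8-(trimethylsilyl)oct-3-en-7-yn-2-ol
Product: 24 (E)-2-methyl-6-methylideneoct-3-en-7-yn-2-ol
Conditions: K2CO3 (cat.), MeOH, 0 °C → rt; used at once as a solution
Reagents that add atoms: none
Why: Base-catalysed methanolysis of the alkynyl C–Si bond; no other group responds.

Step 16
Reactants: 17 (3S,4S,5S,6R)-3-acetoxy-5-(tert-butyldimethylsilyloxy)-1-iodo-4-methoxycyclohex-1-en-6-ol; 24 (E)-2-methyl-6-methylideneoct-3-en-7-yn-2-ol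
Product: 25 (3S,4S,5S,6S)-3-acetoxy-5-(tert-butyldimethylsilyloxy)-1-[(5E)-7-hydroxy-7-methyl-3-methylideneoct-5-en-1-yn-1-yl]-4-methoxycyclohex-1-en-6-ol
Conditions: PdCl2(PPh3)2 (5 mol %), CuI (10 mol %), Et3N, degassed THF, rt
Reagents that add atoms: none
Why: Sonogashira coupling of a 2-iodo allylic alcohol with a terminal alkyne at room temperature; oxidative addition into the vinyl iodide is fast, the free C6 hydroxyl, silyl ether and acetate are spectators, and exclusion of oxygen suppresses Glaser dimerization of 24.

Step 17
Reactants: 25 (3S,4S,5S,6S)-3-acetoxy-5-(tert-butyldimethylsilyloxy)-1-[(5E)-7-hydroxy-7-methyl-3-methylideneoct-5-en-1-yn-1-yl]-4-methoxycyclohex-1-en-6-ol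
Product: 26 (3S,4R,5S,6S)-3-acetoxy-1-[(5E)-7-hydroxy-7-methyl-3-methylideneoct-5-en-1-yn-1-yl]-4-methoxycyclohex-1-ene-5,6-diol, i.e. (1S,4S,5S,6R)-4,5-dihydroxy-3-[(5E)-7-hydroxy-7-methyl-3-methylideneoct-5-en-1-yn-1-yl]-6-methoxycyclohex-2-en-1-yl acetate
Conditions: Bu4NF/AcOH (1:1, 2 equiv), THF, 0 °C → rt
Reagents that add atoms: none
Why: Fluoride desilylation buffered with acetic acid, so that no alkoxide is present to cleave the C3 acetate and no strong acid reaches the tertiary allylic alcohol; a silyl shift between O5 and O6 beforehand would be harmless, since both end up free.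

## Compound list

1 | dimethyl (4R,5R)-2,2-dimethyl-1,3-dioxolane-4,5-dicarboxylate | COC(=O)[C@@H]1OC(C)(C)O[C@H]1C(=O)OC | starting material
2 | vinylmagnesium bromide | C=C[Mg]Br | starting material
3 | divinylzinc | C=C[Zn]C=C | intermediate (not isolated)
4 | (4R,5R)-2,2-dimethyl-1,3-dioxolane-4,5-dicarbaldehyde | O=C[C@@H]1OC(C)(C)O[C@H]1C=O | intermediate (not isolated)
5 | (3S,4S,5S,6S)-4,5-O-isopropylideneocta-1,7-diene-3,4,5,6-tetrol | C=C[C@H](O)[C@@H]1OC(C)(C)O[C@H]1[C@@H](O)C=C | intermediate
6 | (3S,4S,5S,6S)-4,5-O-isopropylidenecyclohex-1-ene-3,4,5,6-tetrol | C1=C[C@H](O)[C@@H]2OC(C)(C)O[C@H]2[C@H]1O | intermediate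
7 | (3S,4R,5R,6S)-3,6-bis(tert-butyldimethylsilyloxy)-4,5-(isopropylidenedioxy)cyclohex-1-ene | C1=C[C@H](O[Si](C)(C)C(C)(C)C)[C@@H]2OC(C)(C)O[C@H]2[C@H]1O[Si](C)(C)C(C)(C)C | intermediate
8 | (3S,4R,5R,6S)-3,6-bis(tert-butyldimethylsilyloxy)cyclohex-1-ene-4,5-diol | C1=C[C@H](O[Si](C)(C)C(C)(C)C)[C@H](O)[C@@H](O)[C@H]1O[Si](C)(C)C(C)(C)C | intermediate
9 | (3S,4R,5R,6S)-3,6-bis(tert-butyldimethylsilyloxy)-4-methoxycyclohex-1-en-5-ol | C1=C[C@H](O[Si](C)(C)C(C)(C)C)[C@H](OC)[C@@H](O)[C@H]1O[Si](C)(C)C(C)(C)C | intermediate
10 | (3S,4S,5S,6S)-4-methoxycyclohex-1-ene-3,5,6-triol | C1=C[C@H](O)[C@H](OC)[C@@H](O)[C@H]1O | intermediate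
11 | cyclic 5,6-O-phenylboronate of 10 (3-OH free) | C1=C[C@H](O)[C@H](OC)[C@@H](O2)[C@H]1OB2c3ccccc3 | intermediate (not isolated)
12 | 3-O-acetyl cyclic 5,6-O-phenylboronate | C1=C[C@H](OC(C)=O)[C@H](OC)[C@@H](O2)[C@H]1OB2c3ccccc3 | intermediate (not isolated)
13 | (3S,4R,5S,6S)-3-acetoxy-4-methoxycyclohex-1-ene-5,6-diol | C1=C[C@H](OC(C)=O)[C@H](OC)[C@@H](O)[C@H]1O | intermediate
14 | (3S,4R,5R)-3-acetoxy-5-hydroxy-4-methoxycyclohex-1-en-6-one | C1=C[C@H](OC(C)=O)[C@H](OC)[C@@H](O)C1=O | intermediate
15 | (3S,4S,5R)-3-acetoxy-5-(tert-butyldimethylsilyloxy)-4-methoxycyclohex-1-en-6-one | C1=C[C@H](OC(C)=O)[C@H](OC)[C@@H](O[Si](C)(C)C(C)(C)C)C1=O | intermediate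
16 | (3S,4S,5R)-3-acetoxy-5-(tert-butyldimethylsilyloxy)-1-iodo-4-methoxycyclohex-1-en-6-one | IC1=C[C@H](OC(C)=O)[C@H](OC)[C@@H](O[Si](C)(C)C(C)(C)C)C1=O | intermediate
17 | (3S,4S,5S,6R)-3-acetoxy-5-(tert-butyldimethylsilyloxy)-1-iodo-4-methoxycyclohex-1-en-6-ol | IC1=C[C@H](OC(C)=O)[C@H](OC)[C@@H](O[Si](C)(C)C(C)(C)C)[C@H]1O | intermediate
18 | 2-methylbut-3-yn-2-ol | C#CC(C)(C)O | starting material
19 | (E)-2-methyl-4-(tributylstannyl)but-3-en-2-ol | CCCC[Sn](CCCC)(CCCC)/C=C/C(C)(C)O | intermediate
20 | 2,3-dibromopropene | C=C(Br)CBr | starting material
21 | (E)-6-bromo-2-methylhepta-3,6-dien-2-ol | C=C(Br)C/C=C/C(C)(C)O | intermediate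
22 | ethynyltrimethylsilane | C#C[Si](C)(C)C | starting material
23 | (E)-2-methyl-6-methylidene-8-(trimethylsilyl)oct-3-en-7-yn-2-ol | C=C(C#C[Si](C)(C)C)C/C=C/C(C)(C)O | intermediate
24 | (E)-2-methyl-6-methylideneoct-3-en-7-yn-2-ol | C=C(C#C)C/C=C/C(C)(C)O | intermediate
25 | (3S,4S,5S,6S)-3-acetoxy-5-(tert-butyldimethylsilyloxy)-1-[(5E)-7-hydroxy-7-methyl-3-methylideneoct-5-en-1-yn-1-yl]-4-methoxycyclohex-1-en-6-ol | C=C(C#CC1=C[C@H](OC(C)=O)[C@H](OC)[C@@H](O[Si](C)(C)C(C)(C)C)[C@H]1O)C/C=C/C(C)(C)O | intermediate
26 | (1S,4S,5S,6R)-4,5-dihydroxy-3-[(5E)-7-hydroxy-7-methyl-3-methylideneoct-5-en-1-yn-1-yl]-6-methoxycyclohex-2-en-1-yl acetate | C=C(C#CC1=C[C@H](OC(C)=O)[C@H](OC)[C@@H](O)[C@H]1O)C/C=C/C(C)(C)O | target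

## Step count and risks

Total: 17 steps. Longest linear sequence: 13 steps (steps 1–11, 16 and 17, from 1). The side chain 24 takes 4 steps (12–15) from 18.

**Step 2 (key step).** The likely failure is intermolecular metathesis (oligomers) winning because the trans ring fusion slows closure. A second is catalyst decay to ruthenium hydrides that isomerize the free allylic alcohols to ketones. The fallback removes both the strain and the free hydroxyls before the ring is closed. It sets out from 5: silylation as in step 3 gives the bis-silyl ether of 5 F2, methanolysis of the acetonide as in step 4 gives (3S,4R,5R,6S)-3,6-bis(tert-butyldimethylsilyloxy)octa-1,7-diene-4,5-diol F3, and metathesis of this unconstrained diene with RuCl2(=CHPh)(H2IMes)(PCy3) should give 8 directly, where the route is rejoined with the same step count.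

**Step 1.** The likely failure is erosion of facial selectivity at one aldehyde (metal chelation by the dioxolane oxygen competing with the Felkin–Anh mode), which gives the unsymmetrical anti,syn diol. The fallback corrects the stereochemistry by oxidation–reduction. It sets out from 5 as obtained, mixed with its C3/C6 epimers. Dess–Martin periodinane converts every isomer into the single C2-symmetric 1,1'-[(4R,5R)-2,2-dimethyl-1,3-dioxolane-4,5-diyl]bis(prop-2-en-1-one) F1. Chelation-controlled 1,2-reduction with Zn(BH4)2 (zinc bridging carbonyl and α-oxygen, hydride entering from the side of the α-hydrogen) is the known route to anti alcohols and should return 5.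

**Step 5.** The likely failures are over-alkylation to the dimethyl ether, silyl migration onto the neighbouring free hydroxyl, or slow reaction between two bulky silyl ethers. The fallback changes the activation mode. It sets out from 8: Bu2SnO in refluxing toluene gives the dibutylstannylene acetal of 8 F4, in which only one tin-bound oxygen is alkylated by MeI/CsF in DMF, and work-up should deliver 9.

**Step 7.** The likely failure is acetylation not staying confined to O3, through incomplete boronate formation or its cleavage by the acetic acid formed. The fallback uses an isolable acetal in place of the transient boronate. It sets out from 10: 2,2-dimethoxypropane with PPTS gives the 5,6-O-isopropylidene derivative of 10 F5, Ac2O/pyridine gives its 3-acetate F6, and aqueous acetic acid at 40 °C removes the cis-acetonide to reach 13.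

**Step 11.** The likely failure is hydride delivery to the wrong face. This could happen if axial attack on the enone half-chair, hindrance from a pseudoaxial C4 methoxy group, or the silyloxy-bearing carbon acting as the large group overrides the intended catalyst control. The fallback accepts the substrate-controlled epimer and inverts it. It sets out from 16: NaBH4/CeCl3·7H2O in MeOH at −78 °C (Luche reduction) gives, if axial attack prevails, the C6-epimeric alcohol F7. Mitsunobu reaction with chloroacetic acid (PPh3, DIAD) inverts C6 to the chloroacetate of 17 F8, and thiourea removes the chloroacetyl group in the presence of the acetate, returning 17.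

## Further compounds

F1 | step 1 | 1,1'-[(4R,5R)-2,2-dimethyl-1,3-dioxolane-4,5-diyl]bis(prop-2-en-1-one) | C=CC(=O)[C@@H]1OC(C)(C)O[C@H]1C(=O)C=C
F2 | step 2 | 3,6-bis-O-(tert-butyldimethylsilyl) ether of 5 | C=C[C@H](O[Si](C)(C)C(C)(C)C)[C@@H]1OC(C)(C)O[C@H]1[C@@H](O[Si](C)(C)C(C)(C)C)C=C
F3 | step 2 | (3S,4R,5R,6S)-3,6-bis(tert-butyldimethylsilyloxy)octa-1,7-diene-4,5-diol | C=C[C@H](O[Si](C)(C)C(C)(C)C)[C@H](O)[C@@H](O)[C@H](C=C)O[Si](C)(C)C(C)(C)C
F4 | step 5 | 4,5-O-dibutylstannylene acetal of 8 | C1=C[C@H](O[Si](C)(C)C(C)(C)C)[C@H](O2)[C@@H](O[Sn]2(CCCC)CCCC)[C@H]1O[Si](C)(C)C(C)(C)C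
F5 | step 7 | 5,6-O-isopropylidene derivative of 10 | C1=C[C@H](O)[C@H](OC)[C@@H](O2)[C@H]1OC2(C)C
F6 | step 7 | 3-O-acetyl-5,6-O-isopropylidene derivative of 10 | C1=C[C@H](OC(C)=O)[C@H](OC)[C@@H](O2)[C@H]1OC2(C)C
F7 | step 11 | C6 epimer of 17 | IC1=C[C@H](OC(C)=O)[C@H](OC)[C@@H](O[Si](C)(C)C(C)(C)C)[C@@H]1O
F8 | step 11 | 6-O-chloroacetate of 17 | IC1=C[C@H](OC(C)=O)[C@H](OC)[C@@H](O[Si](C)(C)C(C)(C)C)[C@H]1OC(=O)CCl
A1 | alternative 1 | shikimic acid | OC(=O)C1=C[C@@H](O)[C@@H](O)[C@H](O)C1
A2 | alternative 1 | benzyl 4,5-di-O-acetyl-3-O-methylshikimate | O=C(OCc1ccccc1)C1=C[C@@H](OC)[C@@H](OC(C)=O)[C@H](OC(C)=O)C1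
A3 | alternative 1 | benzyl 4,5-di-O-acetyl-1,2-dihydroxy-3-O-methyl-1,2-dihydroshikimate | C1[C@@H](OC(C)=O)[C@H](OC(C)=O)[C@H](OC)[C@@H](O)[C@@]1(C(=O)OCc2ccccc2)O
A4 | alternative 2 | L-arabinose (open-chain form) | O=C[C@H](O)[C@@H](O)[C@@H](O)CO
A5 | alternative 2 | (Z)-6-bromo-2,4-bis(tert-butyldimethylsilyloxy)-3-methoxy-8-(triisopropylsilyl)oct-5-en-7-ynal, configuration from A4 | O=C[C@H](O[Si](C)(C)C(C)(C)C)[C@@H](OC)[C@@H](O[Si](C)(C)C(C)(C)C)/C=C(Br)/C#C[Si](C(C)C)(C(C)C)C(C)C
A6 | alternative 2 | 1-(triisopropylsilylethynyl)-3,5-bis(tert-butyldimethylsilyloxy)-4-methoxycyclohex-1-en-6-ol | CC(C)[Si](C(C)C)(C(C)C)C#CC1=C[C@H](O[Si](C)(C)C(C)(C)C)[C@H](OC)[C@@H](O[Si](C)(C)C(C)(C)C)[C@H]1O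
A7 | alternative 3 | D-galactose (open-chain form) | O=C[C@H](O)[C@@H](O)[C@@H](O)[C@H](O)CO
A8 | alternative 3 | methyl 6-deoxy-3,4-O-isopropylidene-2-O-methylhex-5-enopyranoside from A7 (anomeric configuration immaterial) | COC1OC(=C)[C@@H]2OC(C)(C)O[C@@H]2[C@H]1OC
A9 | alternative 3 | 3-hydroxy-4-methoxy-5,6-O-isopropylidenedioxycyclohexanone (ketone at ring C1) | O=C1C[C@H](O)[C@H](OC)[C@@H](O2)[C@H]1OC2(C)C
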